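## Retrosynthetic overview

1. Hedyotol C (24) ⇐ detosylation of 23 ⇐ ester methanolysis of 22 ⇐ one-step isomerisation of the cis-4-aryl-5-styryl-1,3-dioxane 19, which forms the C-9'–C-8' bond (ring A) and the C-7'–O bond (ring B) and sets C-8' and C-7'.
2. Enabling feature: the 1,3-diol O–C-7–C-8–C-9–O of the guaiacyl half, masked as a methylene acetal whose CH2 is the future C-9', lies beside the E-alkene C-8'=C-7' carrying the 4-alkoxy-3,5-dimethoxyphenyl ring. That ring directs the oxocarbenium carbon to C-8' and stabilises the cation at C-7', which the oxygen on C-9 then captures.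
3. 19 ⇐ cross-metathesis of vinyl dioxane 9 (fragment A: C-7, C-8) with styrene 18 (fragment B: the complete erythro arylglycerol β-aryl ether).
4. 9 ⇐ Evans crotonate syn-aldol, reduction, formal; 18 ⇐ Evans glycolate syn-aldol (C-8''), reduction, Mitsunobu inversion at C-7''.
5. Ring order: temporary 1,3-dioxane (step 5), then ring A (C–C closure) and ring B (C–O closure) together in step 13, where the dioxane disappears.

Key step: step 13

Remark: lignan numbering is used (guaiacyl half C-7 to C-9, syringyl half C-7' to C-9', arylglycerol unit C-7'' to C-9''; ring A = O, C-7, C-8, C-8', C-9'; ring B = O, C-7', C-8', C-8, C-9); "tosyl" = 4-methylbenzenesulfonyl; 4-ethenyl-2,6-dimethoxyphenol is assumed to be purchasable.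

## Route

Step 1
Reactants: 1 vanillin
Product: 2 4-formyl-2-methoxyphenyl 4-methylbenzenesulfonate
Conditions: TsCl, Et3N, DMAP (cat.), CH2Cl2, 0 °C → rt
Reagents that add atoms: 4-methylbenzenesulfonyl chloride, Cc1ccc(cc1)S(Cl)(=O)=O
Why: O-sulfonylation of a phenol is reliable, and the tosylate is chosen because it makes the ring a poor donor for the later cationic step and should survive LiBH4, Bu2BOTf and ruthenium alkylidenes; no stereocentre is formed.

Step 2
Reactants: 3 (4S)-4-benzyl-1,3-oxazolidin-2-one; 4 (E)-but-2-enoyl chloride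
Product: 5 (4S)-4-benzyl-3-[(2E)-but-2-enoyl]-1,3-oxazolidin-2-one
Conditions: n-BuLi, THF, −78 °C; then 4, −78 → 0 °C
Reagents that add atoms: none
Why: N-acylation of the lithiated Evans oxazolidinone by an acid chloride; no new stereocentre.

Step 3
Reactants: 5 (4S)-4-benzyl-3-[(2E)-but-2-enoyl]-1,3-oxazolidin-2-one; 2 4-formyl-2-methoxyphenyl 4-methylbenzenesulfonate
Product: 7 (4S)-4-benzyl-3-[(2S,3S)-2-ethenyl-3-hydroxy-3-(3-methoxy-4-tosyloxyphenyl)propanoyl]-1,3-oxazolidin-2-one, via Z-boron dienolate 6 (not isolated)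
Conditions: Bu2BOTf, Et3N, CH2Cl2, −78 → 0 °C; 2, −78 → 0 °C; pH 7 buffer, MeOH, H2O2, 0 °C
Reagents that add atoms: none
Why: Evans syn-aldol reaction: the Z-boron dienolate 6 should react at its α-carbon through a Zimmerman–Traxler chair on the face away from the benzyl group of the dipole-opposed auxiliary, setting C-7 (S) and C-8 in the 2,3-syn relation (2S,3S in 7).

Step 4
Reactants: 7 (4S)-4-benzyl-3-[(2S,3S)-2-ethenyl-3-hydroxy-3-(3-methoxy-4-tosyloxyphenyl)propanoyl]-1,3-oxazolidin-2-one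
Product: 8 4-[(1S,2R)-1-hydroxy-2-(hydroxymethyl)but-3-en-1-yl]-2-methoxyphenyl 4-methylbenzenesulfonate
Conditions: LiBH4, THF–MeOH, 0 °C
Reagents that add atoms: none
Why: Reductive cleavage of the N-acyloxazolidinone by LiBH4 should give the primary alcohol and return the auxiliary while sulfonate and alkene stay inert; no stereocentre is touched (C-8 is named R only because substituent priorities change).

Step 5
Reactants: 8 4-[(1S,2R)-1-hydroxy-2-(hydroxymethyl)but-3-en-1-yl]-2-methoxyphenyl 4-methylbenzenesulfonate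
Product: 9 4-[(4S,5R)-5-ethenyl-1,3-dioxan-4-yl]-2-methoxyphenyl 4-methylbenzenesulfonate (4,5-cis)
Conditions: CH2(OMe)2 (excess), Me3SiOTf (5 mol %), CH2Cl2, 0 °C → rt; Et3N
Reagents that add atoms: dimethoxymethane, COCOC
Why: Acid-catalysed transacetalisation should give the six-membered methylene acetal of the 1,3-diol, which masks both hydroxyls and already places the future C-9' between the two oxygens; the tosylated ring prevents benzylic ionisation and the stereocentres are untouched.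

Step 6
Reactants: 3 (4S)-4-benzyl-1,3-oxazolidin-2-one; 10 chloroacetyl chloride
Product: 11 (4S)-4-benzyl-3-(chloroacetyl)-1,3-oxazolidin-2-one
Conditions: n-BuLi, THF, −78 °C; then 10, −78 °C
Reagents that add atoms: none
Why: N-acylation of the lithiated Evans oxazolidinone by an acid chloride; no new stereocentre.

Step 7
Reactants: 12 4-ethenyl-2,6-dimethoxyphenol; 11 (4S)-4-benzyl-3-(chloroacetyl)-1,3-oxazolidin-2-one
Product: 13 (4S)-4-benzyl-3-[(4-ethenyl-2,6-dimethoxyphenoxy)acetyl]-1,3-oxazolidin-2-one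
Conditions: K2CO3, NaI (10 mol %), acetone, 40 °C
Reagents that add atoms: none
Why: Williamson ether synthesis (iodide-assisted SN2 of the phenoxide at the α-halo imide), which should be fast at an α-carbonyl carbon even for the flanked 2,6-dimethoxyphenoxide; no stereocentre is formed.

Step 8
Reactants: 13 (4S)-4-benzyl-3-[(4-ethenyl-2,6-dimethoxyphenoxy)acetyl]-1,3-oxazolidin-2-one; 2 4-formyl-2-methoxyphenyl 4-methylbenzenesulfonate
Product: 15 (4S)-4-benzyl-3-[(2S,3R)-2-(4-ethenyl-2,6-dimethoxyphenoxy)-3-hydroxy-3-(3-methoxy-4-tosyloxyphenyl)propanoyl]-1,3-oxazolidin-2-one, via Z-boron enolate 14 (not isolated)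
Conditions: Bu2BOTf, Et3N, CH2Cl2, −78 → 0 °C; 2, −78 → 0 °C; pH 7 buffer, MeOH, H2O2, 0 °C
Reagents that add atoms: none
Why: Evans syn-aldol of a glycolate imide: the Z-boron enolate 14 should add through a Zimmerman–Traxler chair on the face opposite the benzyl group, setting C-8'' (the configuration that is R in the later diol) and C-7'' as the syn, i.e. threo, adduct (2S,3R in 15).

Step 9
Reactants: 15 (4S)-4-benzyl-3-[(2S,3R)-2-(4-ethenyl-2,6-dimethoxyphenoxy)-3-hydroxy-3-(3-methoxy-4-tosyloxyphenyl)propanoyl]-1,3-oxazolidin-2-one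
Product: 16 4-[(1R,2R)-2-(4-ethenyl-2,6-dimethoxyphenoxy)-1,3-dihydroxypropyl]-2-methoxyphenyl 4-methylbenzenesulfonate (threo)
Conditions: LiBH4, THF–MeOH, 0 °C
Reagents that add atoms: none
Why: Reductive cleavage of the N-acyloxazolidinone by LiBH4 should give the 1,3-diol and return the auxiliary; no stereocentre is touched (C-8'' is named R only because substituent priorities change).

Step 10
Reactants: 16 4-[(1R,2R)-2-(4-ethenyl-2,6-dimethoxyphenoxy)-1,3-dihydroxypropyl]-2-methoxyphenyl 4-methylbenzenesulfonate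
Product: 17 (2R,3R)-2-(4-ethenyl-2,6-dimethoxyphenoxy)-3-hydroxy-3-(3-methoxy-4-tosyloxyphenyl)propyl acetate
Conditions: AcCl (1.05 equiv), 2,4,6-collidine, CH2Cl2, −78 °C
Reagents that add atoms: acetyl chloride, CC(Cl)=O
Why: Kinetically selective acylation of the primary hydroxyl with an acid chloride and a hindered pyridine at low temperature should leave the flanked secondary benzylic hydroxyl free; no stereocentre is touched.

Step 11
Reactants: 17 (2R,3R)-2-(4-ethenyl-2,6-dimethoxyphenoxy)-3-hydroxy-3-(3-methoxy-4-tosyloxyphenyl)propyl acetate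
Product: 18 (1S,2R)-3-acetoxy-2-(4-ethenyl-2,6-dimethoxyphenoxy)-1-(3-methoxy-4-tosyloxyphenyl)propyl 4-nitrobenzoate (erythro)
Conditions: 4-nitrobenzoic acid, PPh3, DIAD, THF, 0 °C → rt
Reagents that add atoms: 4-nitrobenzoic acid, OC(=O)c1ccc(cc1)[N+](=O)[O-]
Why: Mitsunobu esterification: SN2 displacement of the alkoxyphosphonium ion by 4-nitrobenzoate should invert C-7'' (R to S), converting the threo into the required erythro series while installing a base-labile protecting group; the tosyloxy-substituted ring disfavours an SN1 pathway.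

Step 12
Reactants: 9 4-[(4S,5R)-5-ethenyl-1,3-dioxan-4-yl]-2-methoxyphenyl 4-methylbenzenesulfonate; 18 (1S,2R)-3-acetoxy-2-(4-ethenyl-2,6-dimethoxyphenoxy)-1-(3-methoxy-4-tosyloxyphenyl)propyl 4-nitrobenzoate
Product: 19 (1S,2R)-3-acetoxy-2-(2,6-dimethoxy-4-{(E)-2-[(4S,5R)-4-(3-methoxy-4-tosyloxyphenyl)-1,3-dioxan-5-yl]ethenyl}phenoxy)-1-(3-methoxy-4-tosyloxyphenyl)propyl 4-nitrobenzoate
Conditions: second-generation Hoveyda–Grubbs catalyst RuCl2(H2IMes)(=CH-C6H4-2-OiPr) (5 mol %), 9 (2 equiv), CH2Cl2, 40 °C, argon sparge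
Reagents that add atoms: none
Why: Olefin cross-metathesis between an allylically branched terminal alkene (slow to homodimerise) and an electron-rich styrene should give the E-disubstituted styrene under thermodynamic control with loss of ethene; no stereocentre is involved.

Step 13
Reactants: 19 (1S,2R)-3-acetoxy-2-(2,6-dimethoxy-4-{(E)-2-[(4S,5R)-4-(3-methoxy-4-tosyloxyphenyl)-1,3-dioxan-5-yl]ethenyl}phenoxy)-1-(3-methoxy-4-tosyloxyphenyl)propyl 4-nitrobenzoate
Product: 22 (7S,8R,7'S,8'R,7''S,8''R)-9''-O-acetyl-7''-O-(4-nitrobenzoyl)-4,4''-di-O-tosylhedyotol C, via silylated oxocarbenium triflate 20 (not isolated), via C-7' benzylic cation 21 (not isolated)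
Conditions: Me3SiOTf (0.3 equiv), 2,6-di-tert-butyl-4-methylpyridine (0.1 equiv), CH2Cl2 (0.01 M), −78 → −30 °C; Et3N quench
Reagents that add atoms: none
Why: Proposed new method: Me3SiOTf should open the methylene acetal reversibly; only the oxocarbenium ion on the C-7 oxygen (20, with the C-9 oxygen silylated) is productive, and its CH2 carbon (C-9') should be attacked by C-8' of the E-styrene to close ring A (five-membered, exo with respect to the alkene), giving the benzylic cation 21 at C-7', which the silyl ether oxygen captures to close ring B (five-membered C–O closure, anti to the new C–C bond) with release of the silyl group, so the whole process is an isomerisation needing only catalytic acid. The closest known reactions are acetal-initiated Prins cyclisations and the oxonium–Prins cyclisation of styrenyl homoallylic alcohols to 2,3-disubstituted tetrahydrofurans with capture of the benzylic cation; new here are the methylene acetal as a tethered formaldehyde equivalent and termination by its own second oxygen. C-8' should be set by the ring fusion, because only the cation with C-7' cis to C-9 can reach the C-9 oxygen, whereas the 8,8'-trans cation cannot close and should return by retro-Prins fragmentation. C-7' should be set by anti addition across the E-alkene, equivalent to kinetic closure on the less hindered face of the cation, which places the aryl group exo. The step needs ionisation at the acetal and not at benzylic C-7, no 2-oxonia-Cope leakage from 20, attack through C-8' and not C-7', and no re-ionisation of the product at C-7'; these should be secured by the aryl tosylate (weak donor on the C-7 ring), by the trialkoxyphenyl group that stabilises positive charge at C-7' only, and by low temperature with a hindered pyridine buffer.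

Step 14
Reactants: 22 (7S,8R,7'S,8'R,7''S,8''R)-9''-O-acetyl-7''-O-(4-nitrobenzoyl)-4,4''-di-O-tosylhedyotol C
Product: 23 4,4''-di-O-tosylhedyotol C
Conditions: K2CO3 (0.2 equiv), MeOH–THF, 0 °C → rt; filtration through silica
Reagents that add atoms: none
Why: Base-catalysed transesterification with methanol (Zemplén-type methanolysis) should remove the acetate and the 4-nitrobenzoate while the aryl sulfonates stay in place, so that the 7''-hydroxyl is unmasked before either para-phenoxide exists and 1,6-elimination to a quinone methide is excluded; no stereocentre is touched.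

Step 15
Reactants: 23 4,4''-di-O-tosylhedyotol C
Product: 24 hedyotol C
Conditions: KOH (10 equiv), 1,4-dioxane–H2O, 60 °C, argon; aq. NH4Cl
Reagents that add atoms: none
Why: Alkaline hydrolysis of the aryl sulfonate esters: hydroxide should attack sulfur and release the two phenoxides, the methanol-free medium excludes formation of methyl 4-methylbenzenesulfonate and re-alkylation of a phenoxide, and the benzylic ether and carbinol centres should not ionise under these conditions, so no stereocentre is touched.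

## Compound list

1 | vanillin (4-hydroxy-3-methoxybenzaldehyde) | COc1cc(C=O)ccc1O | starting material
2 | 4-formyl-2-methoxyphenyl 4-methylbenzenesulfonate | COc1cc(C=O)ccc1OS(=O)(=O)c1ccc(C)cc1 | intermediate
3 | (4S)-4-benzyl-1,3-oxazolidin-2-one | O=C1N[C@@H](Cc2ccccc2)CO1 | starting material
4 | (E)-but-2-enoyl chloride | C/C=C/C(Cl)=O | starting material
5 | (4S)-4-benzyl-3-[(2E)-but-2-enoyl]-1,3-oxazolidin-2-one | C/C=C/C(=O)N1[C@@H](Cc2ccccc2)COC1=O | intermediate
6 | (4S)-4-benzyl-3-[(1Z)-1-(dibutylboranyloxy)buta-1,3-dien-1-yl]-1,3-oxazolidin-2-one (Z-boron dienolate) | C=C/C=C(\OB(CCCC)CCCC)N1[C@@H](Cc2ccccc2)COC1=O | intermediate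
7 | (4S)-4-benzyl-3-[(2S,3S)-2-ethenyl-3-hydroxy-3-(3-methoxy-4-tosyloxyphenyl)propanoyl]-1,3-oxazolidin-2-one | COc1cc([C@@H](O)[C@H](C=C)C(=O)N2[C@@H](Cc3ccccc3)COC2=O)ccc1OS(=O)(=O)c1ccc(C)cc1 | intermediate
8 | 4-[(1S,2R)-1-hydroxy-2-(hydroxymethyl)but-3-en-1-yl]-2-methoxyphenyl 4-methylbenzenesulfonate | COc1cc([C@@H](O)[C@@H](CO)C=C)ccc1OS(=O)(=O)c1ccc(C)cc1 | intermediate
9 | 4-[(4S,5R)-5-ethenyl-1,3-dioxan-4-yl]-2-methoxyphenyl 4-methylbenzenesulfonate (4,5-cis) | COc1cc([C@H]2OCOC[C@H]2C=C)ccc1OS(=O)(=O)c1ccc(C)cc1 | intermediate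
10 | chloroacetyl chloride | ClCC(Cl)=O | starting material
11 | (4S)-4-benzyl-3-(chloroacetyl)-1,3-oxazolidin-2-one | ClCC(=O)N1[C@@H](Cc2ccccc2)COC1=O | intermediate
12 | 4-ethenyl-2,6-dimethoxyphenol | COc1cc(C=C)cc(OC)c1O | starting material
13 | (4S)-4-benzyl-3-[(4-ethenyl-2,6-dimethoxyphenoxy)acetyl]-1,3-oxazolidin-2-one | COc1cc(C=C)cc(OC)c1OCC(=O)N1[C@@H](Cc2ccccc2)COC1=O | intermediate
14 | (4S)-4-benzyl-3-[(1Z)-1-(dibutylboranyloxy)-2-(4-ethenyl-2,6-dimethoxyphenoxy)ethenyl]-1,3-oxazolidin-2-one (Z-boron enolate) | COc1cc(C=C)cc(OC)c1O/C=C(\OB(CCCC)CCCC)N1[C@@H](Cc2ccccc2)COC1=O | intermediate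
15 | (4S)-4-benzyl-3-[(2S,3R)-2-(4-ethenyl-2,6-dimethoxyphenoxy)-3-hydroxy-3-(3-methoxy-4-tosyloxyphenyl)propanoyl]-1,3-oxazolidin-2-one | COc1cc([C@@H](O)[C@H](Oc2c(OC)cc(C=C)cc2OC)C(=O)N2[C@@H](Cc3ccccc3)COC2=O)ccc1OS(=O)(=O)c1ccc(C)cc1 | intermediate
16 | 4-[(1R,2R)-2-(4-ethenyl-2,6-dimethoxyphenoxy)-1,3-dihydroxypropyl]-2-methoxyphenyl 4-methylbenzenesulfonate (threo) | COc1cc([C@@H](O)[C@@H](CO)Oc2c(OC)cc(C=C)cc2OC)ccc1OS(=O)(=O)c1ccc(C)cc1 | intermediate
17 | (2R,3R)-2-(4-ethenyl-2,6-dimethoxyphenoxy)-3-hydroxy-3-(3-methoxy-4-tosyloxyphenyl)propyl acetate | COc1cc([C@@H](O)[C@@H](COC(C)=O)Oc2c(OC)cc(C=C)cc2OC)ccc1OS(=O)(=O)c1ccc(C)cc1 | intermediate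
18 | (1S,2R)-3-acetoxy-2-(4-ethenyl-2,6-dimethoxyphenoxy)-1-(3-methoxy-4-tosyloxyphenyl)propyl 4-nitrobenzoate (erythro) | COc1cc([C@H](OC(=O)c2ccc(cc2)[N+](=O)[O-])[C@@H](COC(C)=O)Oc2c(OC)cc(C=C)cc2OC)ccc1OS(=O)(=O)c1ccc(C)cc1 | intermediate
19 | (1S,2R)-3-acetoxy-2-(2,6-dimethoxy-4-{(E)-2-[(4S,5R)-4-(3-methoxy-4-tosyloxyphenyl)-1,3-dioxan-5-yl]ethenyl}phenoxy)-1-(3-methoxy-4-tosyloxyphenyl)propyl 4-nitrobenzoate | COc1cc([C@H]2OCOC[C@H]2/C=C/c2cc(OC)c(O[C@H](COC(C)=O)[C@@H](OC(=O)c3ccc(cc3)[N+](=O)[O-])c3ccc(OS(=O)(=O)c4ccc(C)cc4)c(OC)c3)c(OC)c2)ccc1OS(=O)(=O)c1ccc(C)cc1 | intermediate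
20 | ring-opened oxocarbenium triflate of 19 (CH2=O+ on the C-7 oxygen, Me3Si on the C-9 oxygen; 7S,8R; E-alkene) | COc1cc([C@@H]([O+]=C)[C@@H](CO[Si](C)(C)C)/C=C/c2cc(OC)c(O[C@H](COC(C)=O)[C@@H](OC(=O)c3ccc(cc3)[N+](=O)[O-])c3ccc(OS(=O)(=O)c4ccc(C)cc4)c(OC)c3)c(OC)c2)ccc1OS(=O)(=O)c1ccc(C)cc1.[O-]S(=O)(=O)C(F)(F)F | intermediate
21 | ring A tetrahydrofuran with benzylic cation at C-7' (triflate; C-7, C-8, C-8' as in 22; C-9 oxygen silylated) | COc1cc([C@H]2OC[C@H]([CH+]c3cc(OC)c(O[C@H](COC(C)=O)[C@@H](OC(=O)c4ccc(cc4)[N+](=O)[O-])c4ccc(OS(=O)(=O)c5ccc(C)cc5)c(OC)c4)c(OC)c3)[C@@H]2CO[Si](C)(C)C)ccc1OS(=O)(=O)c1ccc(C)cc1.[O-]S(=O)(=O)C(F)(F)F | intermediate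
22 | (7S,8R,7'S,8'R,7''S,8''R)-9''-O-acetyl-7''-O-(4-nitrobenzoyl)-4,4''-di-O-tosylhedyotol C | COc1cc([C@H]2OC[C@H]3[C@@H]2CO[C@@H]3c2cc(OC)c(O[C@H](COC(C)=O)[C@@H](OC(=O)c3ccc(cc3)[N+](=O)[O-])c3ccc(OS(=O)(=O)c4ccc(C)cc4)c(OC)c3)c(OC)c2)ccc1OS(=O)(=O)c1ccc(C)cc1 | intermediate
23 | 4,4''-di-O-tosylhedyotol C | COc1cc([C@H]2OC[C@H]3[C@@H]2CO[C@@H]3c2cc(OC)c(O[C@H](CO)[C@@H](O)c3ccc(OS(=O)(=O)c4ccc(C)cc4)c(OC)c3)c(OC)c2)ccc1OS(=O)(=O)c1ccc(C)cc1 | intermediate
24 | hedyotol C | COc1cc([C@H]2OC[C@H]3[C@@H]2CO[C@@H]3c2cc(OC)c(O[C@H](CO)[C@@H](O)c3ccc(O)c(OC)c3)c(OC)c2)ccc1O | target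

## Step count and risks

Total step count: 15. Longest linear sequence: 10 steps (steps 6 to 15).

Steps most likely to fail:

**Step 13 (proposed new method).** Three processes could defeat it. Cyclisation could run through the 8,8'-trans mode, whose benzylic cation cannot close ring B and would drain into elimination. Ionisation of the methylene acetal could be slower than re-ionisation of the product ether at C-7', which would epimerise that centre. A 2-oxonia-Cope equilibrium of 20 could erode C-7 and C-8.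

The fallback uses known reactions, sets out from 19 and returns at 22. Stoichiometric SnBr4 in CH2Cl2 at −78 °C forces the acetal-initiated Prins cyclisation with bromide capture; any 8,8'-cis material still closes to 22 on work-up, and the 8,8'-trans manifold is collected as the 8,8'-trans bromo alcohol F1. DBU in toluene at rt eliminates HBr from F1 to give the 4-benzylidene tetrahydrofuran alcohol F2, in which C-8' is no longer stereogenic. TfOH (2 mol %) in CH2Cl2 at −40 → 0 °C then effects the acid-catalysed intramolecular hydroalkoxylation of the electron-rich styrene. Protonation at C-8' is reversible and only the cation with the cis ring fusion is captured by the primary hydroxyl, so this stepwise, stereoconvergent sequence should arrive at 22.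

**Step 12.** The electron-rich styrene 18 could homodimerise to a stilbene faster than it crosses with the allylically branched alkene 9, and turnover could stall.

The fallback replaces metathesis by a Julia–Kocienski olefination; it sets out from 9 and 18 and returns at 19. Ozonolysis of 9 (O3, CH2Cl2–MeOH, −78 °C) with NaBH4 work-up gives the dioxanyl methanol F3. A Mitsunobu reaction with 1-phenyl-1H-tetrazole-5-thiol (PPh3, DIAD) gives the sulfide F4, and oxidation (H2O2, (NH4)6Mo7O24 cat., EtOH) gives the sulfone F5. In parallel, oxidative cleavage of the vinyl group of 18 (OsO4 cat., NaIO4, 2,6-lutidine, dioxane–H2O) gives the aldehyde F6. Adding KN(SiMe3)2 to F5 and F6 in 1,2-dimethoxyethane at −60 °C (Barbier mode) should give the E-alkene 19.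

**Step 11.** At the hindered benzylic carbinol, elimination toward the enol ether or an ion-pair pathway with partial retention could compete with clean SN2 inversion.

The fallback inverts C-7'' by oxidation and reduction; it sets out from 17 and returns at 18. Dess–Martin periodinane (NaHCO3, CH2Cl2) gives the α-aryloxy ketone F7. Corey–Bakshi–Shibata reduction with (S)-1-methyl-3,3-diphenyltetrahydro-1H,3H-pyrrolo[1,2-c][1,3,2]oxazaborole (cat.) and BH3·SMe2 in THF at −20 °C should give the erythro alcohol F8. Acylation with 4-nitrobenzoyl chloride (pyridine, DMAP cat.) with retention then gives 18.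

Further compounds
F1 | step 13 | 8,8'-trans bromo alcohol: {(2S,3R)-4-[bromo(aryl)methyl]-2-(3-methoxy-4-tosyloxyphenyl)tetrahydrofuran-3-yl}methanol carrying the side chain of 19 (C-7' mixture) | COc1cc([C@H]2OC[C@@H](C(Br)c3cc(OC)c(O[C@H](COC(C)=O)[C@@H](OC(=O)c4ccc(cc4)[N+](=O)[O-])c4ccc(OS(=O)(=O)c5ccc(C)cc5)c(OC)c4)c(OC)c3)[C@@H]2CO)ccc1OS(=O)(=O)c1ccc(C)cc1
F2 | step 13 | 4-benzylidene tetrahydrofuran alcohol: [(2S,3R)-4-(arylmethylidene)-2-(3-methoxy-4-tosyloxyphenyl)tetrahydrofuran-3-yl]methanol carrying the side chain of 19 (alkene geometry mixed) | COc1cc([C@H]2OCC(=Cc3cc(OC)c(O[C@H](COC(C)=O)[C@@H](OC(=O)c4ccc(cc4)[N+](=O)[O-])c4ccc(OS(=O)(=O)c5ccc(C)cc5)c(OC)c4)c(OC)c3)[C@@H]2CO)ccc1OS(=O)(=O)c1ccc(C)cc1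
F3 | step 12 | 4-[(4S,5R)-5-(hydroxymethyl)-1,3-dioxan-4-yl]-2-methoxyphenyl 4-methylbenzenesulfonate | COc1cc([C@H]2OCOC[C@H]2CO)ccc1OS(=O)(=O)c1ccc(C)cc1
F4 | step 12 | 2-methoxy-4-[(4S,5R)-5-{[(1-phenyl-1H-tetrazol-5-yl)sulfanyl]methyl}-1,3-dioxan-4-yl]phenyl 4-methylbenzenesulfonate | COc1cc([C@H]2OCOC[C@H]2CSc2nnnn2-c2ccccc2)ccc1OS(=O)(=O)c1ccc(C)cc1
F5 | step 12 | 2-methoxy-4-[(4S,5R)-5-{[(1-phenyl-1H-tetrazol-5-yl)sulfonyl]methyl}-1,3-dioxan-4-yl]phenyl 4-methylbenzenesulfonate | COc1cc([C@H]2OCOC[C@H]2CS(=O)(=O)c2nnnn2-c2ccccc2)ccc1OS(=O)(=O)c1ccc(C)cc1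
F6 | step 12 | (1S,2R)-3-acetoxy-2-(4-formyl-2,6-dimethoxyphenoxy)-1-(3-methoxy-4-tosyloxyphenyl)propyl 4-nitrobenzoate | COc1cc(C=O)cc(OC)c1O[C@H](COC(C)=O)[C@@H](OC(=O)c1ccc(cc1)[N+](=O)[O-])c1ccc(OS(=O)(=O)c2ccc(C)cc2)c(OC)c1
F7 | step 11 | (2R)-2-(4-ethenyl-2,6-dimethoxyphenoxy)-3-(3-methoxy-4-tosyloxyphenyl)-3-oxopropyl acetate | COc1cc(C(=O)[C@@H](COC(C)=O)Oc2c(OC)cc(C=C)cc2OC)ccc1OS(=O)(=O)c1ccc(C)cc1
F8 | step 11 | (2R,3S)-2-(4-ethenyl-2,6-dimethoxyphenoxy)-3-hydroxy-3-(3-methoxy-4-tosyloxyphenyl)propyl acetate (erythro) | COc1cc([C@H](O)[C@@H](COC(C)=O)Oc2c(OC)cc(C=C)cc2OC)ccc1OS(=O)(=O)c1ccc(C)cc1
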